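A closed, stirred vessel at constant temperature holds substrate, free catalyst and impurity. The next run keeps the flask's substrate and impurity and changes its catalyst charge, and the choice lies between twice the charge and 800 µM.

the same everywhere: substrate 21 mM

| flask | free catalyst | impurity | remark |
|---|---|---|---|
| dusk | 48 µM | 20 µM | run made earlier |
| summer | 110 µM | 20 µM | run made earlier |
| noon | 71 µM | 40 µM | run made earlier |
| flask | 71 µM | 20 µM |  |

| run | time / h | product / % | substrate / % |
|---|---|---|---|
| dusk | 1.50 | 74.5 | 25.7 |
| dusk | 3.00 | 94.4 | 4.7 |
| dusk | 5.00 | 99.4 | 1.0 |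
| dusk | 6.00 | 100.1 | 0.3 |
| dusk | 8.00 | 100.1 | 0 |
| dusk | 10.0 | 100.0 | 0.1 |
| dusk | 12.0 | 100.6 | 0 |
| summer | 1.50 | 100.4 | 0.8 |
| summer | 3.00 | 99.9 | 0 |
| summer | 5.00 | 100.0 | 0.8 |
| summer | 6.00 | 100.2 | 0.3 |
| summer | 8.00 | 99.4 | 0.1 |
| summer | 10.0 | 99.7 | 0 |
| summer | 12.0 | 100.0 | 0 |
| noon | 1.00 | 62.6 | 38.2 |
| noon | 2.00 | 88.1 | 12.3 |
| noon | 3.00 | 96.9 | 3.4 |
| noon | 6.00 | 99.8 | 0 |
| noon | 12.0 | 100.0 | 0.3 |

(scatter of a reading: 0.3 percentage points)

- the analysis behind the earlier runs scatters by 0.3 percentage points, standard deviation

- factor on the rate of making product when 30% of the substrate are converted if free catalyst is charged twice over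
- factor on the rate when 30% of the substrate are converted if free catalyst is charged at 800 µM instead

The noon run has 1.48 times the catalyst of the dusk run, yet their substrate readings at 3.00 h are close: 4.7% left at dusk and 3.4% at noon. Read as first-order decay, these give 1.02 /h and 1.13 /h, a ratio of 1.11. Subtracting each run's impurity from its catalyst leaves 28.0 µM and 31.0 µM, a ratio of 1.11.

My reckoning therefore treats the impurity as removing its own amount of catalyst, with impurity as the limiting reagent of that loss. In the flask, free catalyst charged minus impurity charged leaves 51.0 µM, the working catalyst. At equal conversion the substrate is equal, so the factor on the rate is the factor on working catalyst: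

twice the charge: (2 × 71 µM − 20 µM) / 51.0 µM = 2.39

800 µM: (800 µM − 20 µM) / 51.0 µM = 15.3

Twice the charge is the run to make first. Plain proportion says 2 and working catalyst says 2.39, so a reading near 2 would sink the subtraction. The 800 µM charge is also 7.27 times the summer run's 110 µM.

The forecast, using the same subtraction, gives 2.4 and 15, and warns of “a long extrapolation beyond tested loadings”.

    free catalyst + impurity → spent catalyst (k = 1.63 × 10⁶ /M/h)
    substrate + free catalyst → catalyst intermediate A (k = 42000 /M/h)
    catalyst intermediate B → free catalyst + product (k = 1770 /h)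
    catalyst intermediate A → catalyst intermediate B (k = 10400 /h)

The simulation gives 2.39 and 15.4. At 10.0 h the flask holds 71.8% of its catalyst as free catalyst and 28.2% as spent catalyst, with impurity at 0% of its own charge. The flask's working catalyst is 71.8% of its charge. With 800 µM charged, working catalyst comes to 780 µM, which is 97.5% of that charge, and at the same conversion catalyst intermediate A holds 4.11% of the catalyst.

(The runs are calculated on assumed constants, and the scatter is random.)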